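## Retrosynthetic overview

- The Z-cinnamate is made last, by a Still–Gennari olefination on the phosphonoacetate of the macrocyclic alcohol, so no Z-configured acid has to be activated.
- The only ring, the eleven-membered carbocycle, is closed late by intramolecular alkylation of an allylic sulfone carbanion with an allylic chloride (C5–C6 bond), followed by palladium-catalysed desulfonylation.
- The open-chain chloro sulfone comes from one δ-lactone: a lactol Wittig reaction builds the C7=C8 E-olefin, and reduction of the enoate arm gives the sulfone terminus.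
- The stereocentre and the C3=C4 E-olefin are set together by a catalytic asymmetric vinylogous Mukaiyama aldol on an aldehyde ester made from 3,3-dimethylglutaric anhydride.

Assumption: the (R,R)-bisphosphoramide–SiCl4 catalyst delivers the dienolate to the Re face of the aldehyde, which gives the S carbinol (CIP order O > allylic CH2 > CMe2-side CH2 in every intermediate); if the sense is opposite, the enantiomeric catalyst is used.

## Route

Step 1
Reactants: 1 3,3-dimethylglutaric anhydride
Product: 2 5-methoxy-3,3-dimethyl-5-oxopentanoic acid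
Conditions: MeOH, reflux
Reagents that add atoms: methanol (CO)
Why: Alcoholysis of the symmetric cyclic anhydride (nucleophilic acyl substitution) gives the half ester and differentiates the two carboxyl groups; no stereocentre is involved.

Step 2
Reactants: 2 5-methoxy-3,3-dimethyl-5-oxopentanoic acid
Product: 4 methyl 3,3-dimethyl-5-oxopentanoate, via acid chloride 3 (not isolated)
Conditions: (COCl)2, DMF (cat.), CH2Cl2, 0 °C to rt; then H2 (1 atm), Pd/BaSO4, 2,6-lutidine, THF, rt
Reagents that add atoms: none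
Why: Acid chloride formation followed by Rosenmund reduction stops at the aldehyde, because the deactivated palladium surface hydrogenolyses only the C–Cl bond and leaves the methyl ester alone.

Step 3
Reactants: 5 methyl 3-methylbut-2-enoate
Product: 6 tert-butyl[(1-methoxy-3-methylbuta-1,3-dien-1-yl)oxy]dimethylsilane
Conditions: LiN(i-Pr)2, THF, −78 °C; t-BuMe2SiCl, DMPU, −78 °C to rt
Reagents that add atoms: tert-butyl(chloro)dimethylsilane (CC(C)(C)[Si](C)(C)Cl)
Why: γ-Deprotonation of the senecioate and O-silylation of the lithium dienolate (silyl ketene acetal formation) give the vinylogous nucleophile.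

Step 4
Reactants: 4 methyl 3,3-dimethyl-5-oxopentanoate; 6 tert-butyl[(1-methoxy-3-methylbuta-1,3-dien-1-yl)oxy]dimethylsilane
Product: 8 methyl (2E)-4-[(2S)-4,4-dimethyl-6-oxooxan-2-yl]-3-methylbut-2-enoate, via hydroxy diester 7 (not isolated)
Conditions: SiCl4 (1.1 equiv), (R,R)-bisphosphoramide [C20H12(NMe)2P(O)N(Me)]2(CH2)5 derived from N,N'-dimethyl-1,1'-binaphthyl-2,2'-diamine (5 mol %), i-Pr2NEt (10 mol %), CH2Cl2, −78 °C; aq. NaHCO3; then TsOH·H2O (cat.), CH2Cl2, rt
Reagents that add atoms: none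
Why: Catalytic enantioselective vinylogous Mukaiyama aldol addition (Lewis-base-activated SiCl4): γ-attack of the s-trans dienolate on the Re face of the aldehyde sets the S carbinol and the E-trisubstituted enoate, and the δ-hydroxy ester then lactonises, which masks the alcohol and differentiates the two esters.

Step 5
Reactants: 8 methyl (2E)-4-[(2S)-4,4-dimethyl-6-oxooxan-2-yl]-3-methylbut-2-enoate
Product: 9 (6S)-6-[(2E)-4-hydroxy-2-methylbut-2-en-1-yl]-4,4-dimethyloxan-2-ol (anomer mixture)
Conditions: i-Bu2AlH (3.3 equiv), CH2Cl2, −78 °C; aq. potassium sodium tartrate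
Reagents that add atoms: none
Why: Hydride reduction at low temperature stops at the lactol (stable aluminium hemiacetal) while the conjugated ester is reduced 1,2 to the allylic alcohol; the stereocentre is untouched.

Step 6
Reactants: 9 (6S)-6-[(2E)-4-hydroxy-2-methylbut-2-en-1-yl]-4,4-dimethyloxan-2-ol; 10 ethyl 2-(triphenyl-λ5-phosphanylidene)propanoate
Product: 11 ethyl (2E,7S,9E)-7,11-dihydroxy-2,5,5,9-tetramethylundeca-2,9-dienoate
Conditions: PhMe, 90 °C
Reagents that add atoms: none
Why: Wittig olefination of the open hydroxy-aldehyde tautomer with a stabilised α-methyl ylide is E-selective and releases the secondary alcohol; the α-methyl enoate is a poor acceptor, so oxa-Michael closure is slow under these neutral conditions.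

Step 7
Reactants: 11 ethyl (2E,7S,9E)-7,11-dihydroxy-2,5,5,9-tetramethylundeca-2,9-dienoate
Product: 13 ethyl (2E,7S,9E)-11-(benzenesulfonyl)-7-hydroxy-2,5,5,9-tetramethylundeca-2,9-dienoate, via allylic chloride 12 (not isolated)
Conditions: NCS, Me2S, CH2Cl2, −20 to 0 °C; then PhSO2Na, Bu4NI (cat.), DMF, rt
Reagents that add atoms: sodium benzenesulfinate ([Na+].[O-]S(=O)c1ccccc1)
Why: Corey–Kim chlorination converts only the primary allylic alcohol, and SN2 displacement by the sulfinate sulfur gives the allylic sulfone with the E-olefin intact.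

Step 8
Reactants: 13 ethyl (2E,7S,9E)-11-(benzenesulfonyl)-7-hydroxy-2,5,5,9-tetramethylundeca-2,9-dienoate
Product: 14 (2E,7S,9E)-11-(benzenesulfonyl)-2,5,5,9-tetramethylundeca-2,9-diene-1,7-diol
Conditions: i-Bu2AlH (3.5 equiv), CH2Cl2, −78 °C; aq. potassium sodium tartrate
Reagents that add atoms: none
Why: 1,2-Reduction of the enoate gives the E-allylic alcohol; the sulfone and both olefins are inert to the hydride at this temperature.

Step 9
Reactants: 14 (2E,7S,9E)-11-(benzenesulfonyl)-2,5,5,9-tetramethylundeca-2,9-diene-1,7-diol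
Product: 15 (2E,5S,9E)-1-(benzenesulfonyl)-11-chloro-3,7,7,10-tetramethylundeca-2,9-dien-5-ol
Conditions: NCS, Me2S, CH2Cl2, −20 to 0 °C
Reagents that add atoms: N-chlorosuccinimide (O=C1CCC(=O)N1Cl)
Why: Corey–Kim chlorination again selects the primary allylic alcohol over the secondary one (no base is added, so the secondary alcohol is returned on work-up).

Step 10
Reactants: 15 (2E,5S,9E)-1-(benzenesulfonyl)-11-chloro-3,7,7,10-tetramethylundeca-2,9-dien-5-ol
Product: 16 (1S,3E,7E)-5-(benzenesulfonyl)-3,7,10,10-tetramethylcycloundeca-3,7-dien-1-ol (C5 epimers)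
Conditions: LiN(SiMe3)2 (2.2 equiv), THF, 0 °C to rt, slow addition of 15 (final 2 mM)
Reagents that add atoms: none
Why: Intramolecular SN2 alkylation of the α-sulfonyl allylic carbanion (sulfone-based allyl–allyl coupling, the alkoxide being a spectator) at high dilution closes the eleven-membered ring by α-attack; both E-olefins and C1 are unaffected, and the new C5 centre is removed in the next step.

Step 11
Reactants: 16 (1S,3E,7E)-5-(benzenesulfonyl)-3,7,10,10-tetramethylcycloundeca-3,7-dien-1-ol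
Product: 17 (1S,3E,7E)-3,7,10,10-tetramethylcycloundeca-3,7-dien-1-ol
Conditions: LiBHEt3 (4 equiv), PdCl2(dppp) [dppp = Ph2P(CH2)3PPh2] (5 mol %), THF, 0 °C
Reagents that add atoms: none
Why: Palladium-catalysed reductive desulfonylation: zerovalent palladium ionises the allylic sulfone to a π-allyl complex and hydride is delivered to the less substituted terminus C5, so the C3=C4 E-olefin stays in place.

Step 12
Reactants: 17 (1S,3E,7E)-3,7,10,10-tetramethylcycloundeca-3,7-dien-1-ol; 18 2-[bis(2,2,2-trifluoroethoxy)phosphoryl]acetic acid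
Product: 19 (1S,3E,7E)-3,7,10,10-tetramethylcycloundeca-3,7-dien-1-yl 2-[bis(2,2,2-trifluoroethoxy)phosphoryl]acetate
Conditions: N,N'-dicyclohexylcarbodiimide, 4-(dimethylamino)pyridine (cat.), CH2Cl2, 0 °C to rt
Reagents that add atoms: none
Why: Steglich esterification acylates the alcohol oxygen without breaking the C1–O bond, so the S configuration is retained.

Step 13
Reactants: 19 (1S,3E,7E)-3,7,10,10-tetramethylcycloundeca-3,7-dien-1-yl 2-[bis(2,2,2-trifluoroethoxy)phosphoryl]acetate; 20 4-[(tert-butyldimethylsilyl)oxy]benzaldehyde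
Product: 21 (1S,3E,7E)-3,7,10,10-tetramethylcycloundeca-3,7-dien-1-yl (2Z)-3-{4-[(tert-butyldimethylsilyl)oxy]phenyl}prop-2-enoate
Conditions: KN(SiMe3)2, 18-crown-6, THF, −78 °C
Reagents that add atoms: none
Why: Still–Gennari variant of the Horner–Wadsworth–Emmons olefination: the electron-poor trifluoroethyl phosphonate eliminates rapidly from the kinetically formed adduct, giving the Z-cinnamate.

Step 14
Reactants: 21 (1S,3E,7E)-3,7,10,10-tetramethylcycloundeca-3,7-dien-1-yl (2Z)-3-{4-[(tert-butyldimethylsilyl)oxy]phenyl}prop-2-enoate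
Product: 22 (1S,3E,7E)-3,7,10,10-tetramethylcycloundeca-3,7-dien-1-yl (2Z)-3-(4-hydroxyphenyl)prop-2-enoate
Conditions: Bu4NF, AcOH, THF, 0 °C
Reagents that add atoms: none
Why: Fluoride-mediated cleavage of the aryl silyl ether, buffered with acetic acid so that the Z-enoate and the ester linkage are not disturbed.

## Compound list

1 | 3,3-dimethylglutaric anhydride (4,4-dimethyloxane-2,6-dione) | CC1(C)CC(=O)OC(=O)C1 | starting material
2 | 5-methoxy-3,3-dimethyl-5-oxopentanoic acid | COC(=O)CC(C)(C)CC(=O)O | intermediate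
3 | methyl 5-chloro-3,3-dimethyl-5-oxopentanoate (acid chloride) | COC(=O)CC(C)(C)CC(=O)Cl | intermediate
4 | methyl 3,3-dimethyl-5-oxopentanoate | COC(=O)CC(C)(C)CC=O | intermediate
5 | methyl 3-methylbut-2-enoate | COC(=O)C=C(C)C | starting material
6 | tert-butyl[(1-methoxy-3-methylbuta-1,3-dien-1-yl)oxy]dimethylsilane | COC(O[Si](C)(C)C(C)(C)C)=CC(C)=C | intermediate
7 | dimethyl (2E,5S)-5-hydroxy-3,7,7-trimethylnon-2-enedioate (hydroxy diester) | COC(=O)/C=C(\C)C[C@@H](O)CC(C)(C)CC(=O)OC | intermediate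
8 | methyl (2E)-4-[(2S)-4,4-dimethyl-6-oxooxan-2-yl]-3-methylbut-2-enoate | COC(=O)/C=C(\C)C[C@@H]1CC(C)(C)CC(=O)O1 | intermediate
9 | (6S)-6-[(2E)-4-hydroxy-2-methylbut-2-en-1-yl]-4,4-dimethyloxan-2-ol (anomer mixture) | OC/C=C(\C)C[C@@H]1CC(C)(C)CC(O)O1 | intermediate
10 | ethyl 2-(triphenyl-λ5-phosphanylidene)propanoate | CCOC(=O)C(C)=P(c1ccccc1)(c1ccccc1)c1ccccc1 | starting material
11 | ethyl (2E,7S,9E)-7,11-dihydroxy-2,5,5,9-tetramethylundeca-2,9-dienoate | OC/C=C(\C)C[C@@H](O)CC(C)(C)C/C=C(\C)C(=O)OCC | intermediate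
12 | ethyl (2E,7S,9E)-11-chloro-7-hydroxy-2,5,5,9-tetramethylundeca-2,9-dienoate (allylic chloride) | ClC/C=C(\C)C[C@@H](O)CC(C)(C)C/C=C(\C)C(=O)OCC | intermediate
13 | ethyl (2E,7S,9E)-11-(benzenesulfonyl)-7-hydroxy-2,5,5,9-tetramethylundeca-2,9-dienoate | O=S(=O)(C/C=C(\C)C[C@@H](O)CC(C)(C)C/C=C(\C)C(=O)OCC)c1ccccc1 | intermediate
14 | (2E,7S,9E)-11-(benzenesulfonyl)-2,5,5,9-tetramethylundeca-2,9-diene-1,7-diol | O=S(=O)(C/C=C(\C)C[C@@H](O)CC(C)(C)C/C=C(\C)CO)c1ccccc1 | intermediate
15 | (2E,5S,9E)-1-(benzenesulfonyl)-11-chloro-3,7,7,10-tetramethylundeca-2,9-dien-5-ol | O=S(=O)(C/C=C(\C)C[C@@H](O)CC(C)(C)C/C=C(\C)CCl)c1ccccc1 | intermediate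
16 | (1S,3E,7E)-5-(benzenesulfonyl)-3,7,10,10-tetramethylcycloundeca-3,7-dien-1-ol (C5 epimers) | C/C1=C\CC(C)(C)C[C@H](O)C/C(C)=C/C(S(=O)(=O)c2ccccc2)C1 | intermediate
17 | (1S,3E,7E)-3,7,10,10-tetramethylcycloundeca-3,7-dien-1-ol | C/C1=C\CC(C)(C)C[C@H](O)C/C(C)=C/CC1 | intermediate
18 | 2-[bis(2,2,2-trifluoroethoxy)phosphoryl]acetic acid | OC(=O)CP(=O)(OCC(F)(F)F)OCC(F)(F)F | starting material
19 | (1S,3E,7E)-3,7,10,10-tetramethylcycloundeca-3,7-dien-1-yl 2-[bis(2,2,2-trifluoroethoxy)phosphoryl]acetate | C/C1=C\CC(C)(C)C[C@H](OC(=O)CP(=O)(OCC(F)(F)F)OCC(F)(F)F)C/C(C)=C/CC1 | intermediate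
20 | 4-[(tert-butyldimethylsilyl)oxy]benzaldehyde | O=Cc1ccc(O[Si](C)(C)C(C)(C)C)cc1 | starting material
21 | (1S,3E,7E)-3,7,10,10-tetramethylcycloundeca-3,7-dien-1-yl (2Z)-3-{4-[(tert-butyldimethylsilyl)oxy]phenyl}prop-2-enoate | C/C1=C\CC(C)(C)C[C@H](OC(=O)/C=C\c2ccc(O[Si](C)(C)C(C)(C)C)cc2)C/C(C)=C/CC1 | intermediate
22 | (1S,3E,7E)-3,7,10,10-tetramethylcycloundeca-3,7-dien-1-yl (2Z)-3-(4-hydroxyphenyl)prop-2-enoate | C/C1=C\CC(C)(C)C[C@H](OC(=O)/C=C\c2ccc(O)cc2)C/C(C)=C/CC1 | target

## Step count and risks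

Total step count: 14. Longest linear sequence: 13 steps (steps 1, 2 and 4 to 14); step 3 is a one-step side branch.

First risk, step 4. The enolisable, β-quaternary aliphatic aldehyde may react slowly or with reduced enantioselectivity in the vinylogous aldol. The fallback sets out from 4. Asymmetric propargylation with 4,4,5,5-tetramethyl-2-(propa-1,2-dien-1-yl)-1,3,2-dioxaborolane, catalysed by the enantiomer of the 3,3'-bis(2,4,6-triisopropylphenyl)-1,1'-binaphthyl-2,2'-diyl hydrogen phosphate that gives Re-face addition, is followed by acid lactonisation (TsOH·H2O) to give (6S)-4,4-dimethyl-6-(prop-2-yn-1-yl)oxan-2-one F1. Syn-methylalumination of the alkyne (Me3Al, Cp2ZrCl2 cat., CH2Cl2) and trapping of the alkenylalane with methyl chloroformate installs the E-β-methyl enoate. The fallback comes back to the route at 8.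

Second risk, step 10. Closure of the strained eleven-membered ring as a dianion may be outrun by oligomerisation or elimination. The fallback sets out from 15 and closes the ring on a protected monoanion instead. Silylation (t-BuMe2SiOTf, 2,6-lutidine, CH2Cl2, −78 °C) gives tert-butyl{[(2E,5S,9E)-1-(benzenesulfonyl)-11-chloro-3,7,7,10-tetramethylundeca-2,9-dien-5-yl]oxy}dimethylsilane F2. High-dilution cyclisation with LiN(SiMe3)2 in THF gives {[(1S,3E,7E)-5-(benzenesulfonyl)-3,7,10,10-tetramethylcycloundeca-3,7-dien-1-yl]oxy}(tert-butyl)dimethylsilane F3. Desulfonylation with LiBHEt3 and PdCl2(dppp) gives tert-butyldimethyl{[(1S,3E,7E)-3,7,10,10-tetramethylcycloundeca-3,7-dien-1-yl]oxy}silane F4. Desilylation with Bu4NF in THF comes back to the route at 17.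

Third risk, step 13. The Z-selectivity of the olefination on the hindered macrocyclic ester may be incomplete, and the Z/E pair may be hard to separate. The fallback sets out from 17 and makes the cis-olefin by semihydrogenation instead. tert-Butyl(4-ethynylphenoxy)dimethylsilane is lithiated (n-BuLi, THF, −78 °C) and carboxylated with CO2 to give 3-{4-[(tert-butyldimethylsilyl)oxy]phenyl}prop-2-ynoic acid F5. Esterification of 17 with this acid (N,N'-dicyclohexylcarbodiimide, 4-(dimethylamino)pyridine, CH2Cl2) gives (1S,3E,7E)-3,7,10,10-tetramethylcycloundeca-3,7-dien-1-yl 3-{4-[(tert-butyldimethylsilyl)oxy]phenyl}prop-2-ynoate F6. Hydrogenation over Pd/CaCO3 poisoned with Pb(OAc)2 and quinoline (H2, 1 atm, EtOAc) stops at the cis-alkene and leaves the trisubstituted ring olefins alone. The fallback comes back to the route at 21.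

Further compounds

F1 | step 4 | (6S)-4,4-dimethyl-6-(prop-2-yn-1-yl)oxan-2-one | C#CC[C@@H]1CC(C)(C)CC(=O)O1
F2 | step 10 | tert-butyl{[(2E,5S,9E)-1-(benzenesulfonyl)-11-chloro-3,7,7,10-tetramethylundeca-2,9-dien-5-yl]oxy}dimethylsilane | O=S(=O)(C/C=C(\C)C[C@@H](O[Si](C)(C)C(C)(C)C)CC(C)(C)C/C=C(\C)CCl)c1ccccc1
F3 | step 10 | {[(1S,3E,7E)-5-(benzenesulfonyl)-3,7,10,10-tetramethylcycloundeca-3,7-dien-1-yl]oxy}(tert-butyl)dimethylsilane | C/C1=C\CC(C)(C)C[C@H](O[Si](C)(C)C(C)(C)C)C/C(C)=C/C(S(=O)(=O)c2ccccc2)C1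
F4 | step 10 | tert-butyldimethyl{[(1S,3E,7E)-3,7,10,10-tetramethylcycloundeca-3,7-dien-1-yl]oxy}silane | C/C1=C\CC(C)(C)C[C@H](O[Si](C)(C)C(C)(C)C)C/C(C)=C/CC1
F5 | step 13 | 3-{4-[(tert-butyldimethylsilyl)oxy]phenyl}prop-2-ynoic acid | OC(=O)C#Cc1ccc(O[Si](C)(C)C(C)(C)C)cc1
F6 | step 13 | (1S,3E,7E)-3,7,10,10-tetramethylcycloundeca-3,7-dien-1-yl 3-{4-[(tert-butyldimethylsilyl)oxy]phenyl}prop-2-ynoate | C/C1=C\CC(C)(C)C[C@H](OC(=O)C#Cc2ccc(O[Si](C)(C)C(C)(C)C)cc2)C/C(C)=C/CC1
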